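**Retrosynthetic overview**
1. Chain numbering: C1 = ketone carbon, C2–C10 = nine CH2 groups, C11 = benzylic CH2 on the 2-hydroxyphenyl ring. Last disconnection: the four phenols come from four aryl methyl ethers in one global O-demethylation.
2. Key disconnection C10–C11: C10 is a primary alkyl radical and C11 is the C=N carbon of 2-methoxybenzaldehyde N-tosylhydrazone (aldehyde oxidation level; sulfinate and N2 are traceless activators).
3. The C10 radical comes from a temporary ring. Joining C10 back to C1 gives 1-(2,4,6-trimethoxyphenyl)cyclodecan-1-ol, whose alkoxy radical breaks C1–C10, so C1=O, the open C2–C10 chain and the C10–C11 bond arise in one operation. The carbinol is one step from 1,3,5-trimethoxybenzene and cyclodecanone.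
4. Enabling feature: C1 is bonded directly to the electron-rich 1,3,5-trioxygenated benzene ring, a built-in redox antenna for O–H activation. C1 is linked to C10 only by unbranched, unfunctionalised CH2 groups, so the temporary ring is a symmetric, strained cyclodecane with two equivalent C1–CH2 bonds. C11 is a benzylic CH2 that maps onto an aryl aldehyde carbon.
5. Ring order: no ring of the target has to be formed, and both benzene rings are bought intact. The only ring event is the opening of the purchased ten-membered carbocycle in the key step.

Key step: step 3

Remark: the target has no stereocentre, stereogenic axis or C=C bond. It is achiral, so no absolute stereocontrol is needed and the route delivers the single compound drawn.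

**Step 1**
Reactants: 1 1,3,5-trimethoxybenzene; 2 cyclodecanone
Product: 4 1-(2,4,6-trimethoxyphenyl)cyclodecan-1-ol, via 2,4,6-trimethoxyphenyllithium 3 (not isolated)
Conditions: 1, n-BuLi, TMEDA, THF, 0 °C → rt; then 2 premixed with LaCl3·2LiCl, THF, −78 → 0 °C; H2O quench; basic alumina
Reagents that add atoms: none
Why: Directed ortho-lithiation at the position flanked by two methoxy groups followed by lanthanide-assisted 1,2-addition of the aryllithium to the ketone should work because the oxophilic La(III) salt activates the sluggish medium-ring carbonyl and suppresses enolisation, while the purely basic work-up keeps the ionisable tertiary benzylic alcohol from dehydrating; no stereocentre is formed.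

**Step 2**
Reactants: 5 2-methoxybenzaldehyde
Product: 6 (E)-N'-(2-methoxybenzylidene)-4-methylbenzenesulfonohydrazide
Conditions: TsNHNH2, MeOH, rt; filtration of the crystalline product
Reagents that add atoms: p-toluenesulfonyl hydrazide, Cc1ccc(cc1)S(=O)(=O)NN
Why: Hydrazone formation by condensation of an aromatic aldehyde with a sulfonyl hydrazide is fast without added acid and should deliver the thermodynamically preferred E isomer, with no stereocentre formed.

**Step 3**
Reactants: 4 1-(2,4,6-trimethoxyphenyl)cyclodecan-1-ol; 6 (E)-N'-(2-methoxybenzylidene)-4-methylbenzenesulfonohydrazide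
Product: 9 11-(2-methoxyphenyl)-1-(2,4,6-trimethoxyphenyl)undecan-1-one, via tosylhydrazide adduct 7 (not isolated), via benzylic diazene 8 (not isolated)
Conditions: 6 (1.5 equiv), [Ir(dF(CF3)ppy)2(5,5′-dCF3bpy)]PF6 (2 mol %), 2,4,6-collidine (2 equiv), MeCN (0.2 M), 450 nm LEDs, rt, Ar; then K2CO3, MeOH, 60 °C, same flask
Reagents that add atoms: none
Why: Proposed new method: the excited Ir(III) complex oxidises the trimethoxyphenyl ring of 4 and, with collidine accepting the O–H proton, the arene radical cation passes the hole to oxygen (proton-coupled electron transfer) to give the tertiary alkoxy radical, whose β-scission of a C1–CH2 ring bond releases the medium-ring strain and unveils the aryl ketone together with the primary C10 radical. This nucleophilic radical adds in Giese fashion to the C=N carbon (C11) of the stable acceptor 6, the hydrazinyl radical so formed is reduced by Ir(II) and protonated by collidinium to 7, which closes a redox-neutral cycle, and K2CO3/MeOH then expels sulfinate to give diazene 8, which loses N2 in a Wolff–Kishner-type step and leaves C11 as CH2. The closest known reaction types are the photocatalytic PCET ring-opening of 1-(alkoxyaryl)cycloalkanols with intermolecular capture of the distal radical, and the photocatalytic addition of alkyl radicals to aldehyde N-sulfonylhydrazones followed by base-induced loss of sulfinate and N2 as a C(sp3)–C(sp3) coupling; only the merger of the two is new. No ring is closed (the temporary ten-membered ring is opened) and no lasting stereocentre arises, since C11 is stereogenic only in racemic 7 and 8 and ends as CH2. The site of C–C cleavage is secured by the symmetry of 4 (both C1–CH2 bonds are equivalent, loss of an aryl radical is prohibitive), and chemoselective oxidation by the trialkoxyarene of 4 being the most easily oxidised π-system present, whereas the ring of 9 is deactivated by its new acyl group. Capture of the C10 radical ahead of hydrogen-atom transfer is secured by omitting any H-atom donor, by blocking all Minisci positions of the base, and by using 6 in excess at high concentration.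

**Step 4**
Reactants: 9 11-(2-methoxyphenyl)-1-(2,4,6-trimethoxyphenyl)undecan-1-one
Product: 10 11-(2-hydroxyphenyl)-1-(2,4,6-trihydroxyphenyl)undecan-1-one (target)
Conditions: BBr3 (excess), CH2Cl2, −78 °C → rt; then H2O
Reagents that add atoms: none
Why: Boron tribromide cleavage of aryl methyl ethers (Lewis-acid complexation of each ether oxygen, then SN2 attack of bromide on methyl, helped at both ortho positions by chelation to the ketone) should free all four phenols while the saturated chain and the electron-rich aryl ketone stay untouched, and no stereocentre is involved.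

**Compound list**
1 | 1,3,5-trimethoxybenzene | COc1cc(OC)cc(OC)c1 | starting material
2 | cyclodecanone | O=C1CCCCCCCCC1 | starting material
3 | 2,4,6-trimethoxyphenyllithium | [Li]c1c(OC)cc(OC)cc1OC | intermediate
4 | 1-(2,4,6-trimethoxyphenyl)cyclodecan-1-ol | OC1(CCCCCCCCC1)c1c(OC)cc(OC)cc1OC | intermediate
5 | 2-methoxybenzaldehyde | COc1ccccc1C=O | starting material
6 | (E)-N'-(2-methoxybenzylidene)-4-methylbenzenesulfonohydrazide | COc1ccccc1/C=N/NS(=O)(=O)c1ccc(C)cc1 | intermediate
7 | N'-[1-(2-methoxyphenyl)-11-oxo-11-(2,4,6-trimethoxyphenyl)undecyl]-4-methylbenzenesulfonohydrazide (racemic) | O=C(CCCCCCCCCC(NNS(=O)(=O)c1ccc(C)cc1)c1ccccc1OC)c1c(OC)cc(OC)cc1OC | intermediate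
8 | 11-diazenyl-11-(2-methoxyphenyl)-1-(2,4,6-trimethoxyphenyl)undecan-1-one (racemic) | O=C(CCCCCCCCCC(N=N)c1ccccc1OC)c1c(OC)cc(OC)cc1OC | intermediate
9 | 11-(2-methoxyphenyl)-1-(2,4,6-trimethoxyphenyl)undecan-1-one | O=C(CCCCCCCCCCc1ccccc1OC)c1c(OC)cc(OC)cc1OC | intermediate
10 | 11-(2-hydroxyphenyl)-1-(2,4,6-trihydroxyphenyl)undecan-1-one | O=C(CCCCCCCCCCc1ccccc1O)c1c(O)cc(O)cc1O | target

**Total step count:** 4. **Longest linear sequence:** 3 (steps 1, 3, 4).

**Steps most likely to fail**

Step 3 (new method).
- What may go wrong: the stabilised trialkoxyarene radical cation may take its electron back before the O–H bond is activated. The excited catalyst may be quenched unproductively by the hydrazone N–H. The alkoxy or C10 radical may be lost to transannular or 1,5-hydrogen transfer before C–C bond formation.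
- Fallback: it uses known chemistry, sets out from 1 and comes back at 9. Friedel–Crafts acylation of 1 with undec-10-enoic acid and trifluoroacetic anhydride (CH2Cl2, rt) should give 1-(2,4,6-trimethoxyphenyl)undec-10-en-1-one F1. Olefin cross-metathesis of this with commercial 2-vinylanisole (second-generation Ru–NHC isopropoxybenzylidene catalyst, CH2Cl2, 40 °C) makes the same C10–C11 connection as an alkene, (E)-11-(2-methoxyphenyl)-1-(2,4,6-trimethoxyphenyl)undec-10-en-1-one F2. Hydrogenation (H2, Pd/C, EtOAc) then saturates it to 9.

Step 1.
- What may go wrong: the basic, hindered aryllithium may enolise the medium-ring ketone instead of adding to it. The tertiary benzylic alcohol may ionise and dehydrate during isolation.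
- Fallback: it sets out from 1 and comes back at 9, and it replaces the ring-opening radical source by a decarboxylative one. Acylation of 1 with 11-methoxy-11-oxoundecanoic acid and trifluoroacetic anhydride should give methyl 11-oxo-11-(2,4,6-trimethoxyphenyl)undecanoate F3. Saponification (LiOH, THF/H2O) gives 11-oxo-11-(2,4,6-trimethoxyphenyl)undecanoic acid F4. Esterification with N-hydroxyphthalimide and diisopropylcarbodiimide gives 1,3-dioxoisoindolin-2-yl 11-oxo-11-(2,4,6-trimethoxyphenyl)undecanoate F5. The known photocatalytic reductive decarboxylative coupling of such redox-active esters with aldehyde sulfonylhydrazones is then run with 6 (organic dye, dihydropyridine reductant, visible light; then K2CO3, heat) and leads to 9.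

Step 4.
- What may go wrong: cleavage of the para-methoxy group may stay incomplete. The Lewis acid may strip the acyl chain from the very electron-rich ring (retro-Friedel–Crafts).
- Fallback: it sets out from 5 and comes back at 10, and it never protects the phloroglucinol ring. Wittig olefination of 5 with the ylide from (9-carboxynonyl)triphenylphosphonium bromide (2 equiv NaHMDS, THF) should give mainly (Z)-11-(2-methoxyphenyl)undec-10-enoic acid F6. Hydrogenation (H2, Pd/C) gives 11-(2-methoxyphenyl)undecanoic acid F7. BBr3 cleaves the single, unhindered anisole ether to 11-(2-hydroxyphenyl)undecanoic acid F8. Friedel–Crafts C-acylation of free phloroglucinol (excess) with this acid in BF3·OEt2 at 80 °C gives 10 directly.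

**Further compounds**
F1 | step 3 | 1-(2,4,6-trimethoxyphenyl)undec-10-en-1-one | O=C(CCCCCCCCC=C)c1c(OC)cc(OC)cc1OC
F2 | step 3 | (E)-11-(2-methoxyphenyl)-1-(2,4,6-trimethoxyphenyl)undec-10-en-1-one | O=C(CCCCCCCC/C=C/c1ccccc1OC)c1c(OC)cc(OC)cc1OC
F3 | step 1 | methyl 11-oxo-11-(2,4,6-trimethoxyphenyl)undecanoate | COC(=O)CCCCCCCCCC(=O)c1c(OC)cc(OC)cc1OC
F4 | step 1 | 11-oxo-11-(2,4,6-trimethoxyphenyl)undecanoic acid | OC(=O)CCCCCCCCCC(=O)c1c(OC)cc(OC)cc1OC
F5 | step 1 | 1,3-dioxoisoindolin-2-yl 11-oxo-11-(2,4,6-trimethoxyphenyl)undecanoate | O=C(CCCCCCCCCC(=O)c1c(OC)cc(OC)cc1OC)ON1C(=O)c2ccccc2C1=O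
F6 | step 4 | (Z)-11-(2-methoxyphenyl)undec-10-enoic acid | OC(=O)CCCCCCCC/C=C\c1ccccc1OC
F7 | step 4 | 11-(2-methoxyphenyl)undecanoic acid | OC(=O)CCCCCCCCCCc1ccccc1OC
F8 | step 4 | 11-(2-hydroxyphenyl)undecanoic acid | OC(=O)CCCCCCCCCCc1ccccc1O
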